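**Retrosynthetic overview**
1. Target 32 is a trans-fused α-methylene-γ-butyrolactone (ring B: O, C8, C7, C11, C12; C13 exocyclic) on a cyclodeca-1(10),4-diene (ring A: C1–C10; C14 on C10, C15 on C4). The last step is 1,2-reduction of the C14 enal 31.
2. The key disconnection is C8–C9, which closes ring A. It is a decarboxylative radical addition–elimination of the monocyclic seco acid 28, joining two carbons that are both electrophilic by nature (a carbinol carbon and an enal β-carbon).
3. Enabling feature: C8 is the O-bearing γ-carbon of ring B, so a carboxyl group on it is a traceless radical handle. C9 is the CH2 end of the C9–C10(C14)=C1 allyl unit, which becomes the β-carbon of a 2-substituted acrolein once C14 is CHO and C1 carries acetate. C7 of ring B steers the new C8 centre.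
4. Seco acid 28 comes from aldehyde 23 plus bromoacrolein acetal 24 (C1–C10 bond), acid 21 (C15 ester) and lactone 15. Ring B is made by cyclocarbonylation of alkynyl diol 14.
5. Diol 14 comes from (S)-3-hydroxy-γ-butyrolactone 10, whose carbinol sets C7 by trans-alkylation, and allylic bromide 9, whose C4=C5 geometry is set by syn-carbocupration of ynoate 3. Ring order: B (step 8), then A (step 19).

Key step: step 19

Remark: the C1 carbinol centre (26, 27, 28) and the anomeric centre of 13 are carried as epimer mixtures, because both centres are destroyed later.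
Remark: 24 is taken as commercial; otherwise it is made by bromination and dehydrobromination of acrolein diethyl acetal.

**Step 1**
Reactants: 1 tert-butyldimethyl(prop-2-yn-1-yloxy)silane
Product: 3 methyl 4-[(tert-butyldimethylsilyl)oxy]but-2-ynoate, via lithium acetylide 2 (not isolated)
Conditions: n-BuLi, THF, −78 °C; ClCO2Me, −78 °C to 0 °C
Reagents that add atoms: methyl chloroformate, COC(=O)Cl
Why: Deprotonation of a terminal alkyne and C-acylation of the acetylide by a chloroformate is the standard alkynoate synthesis, and the silyl ether is inert to it.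

**Step 2**
Reactants: 3 methyl 4-[(tert-butyldimethylsilyl)oxy]but-2-ynoate; 4 2-(2-bromoethyl)-1,3-dioxolane
Product: 7 methyl (Z)-3-{[(tert-butyldimethylsilyl)oxy]methyl}-5-(1,3-dioxolan-2-yl)pent-2-enoate, via Grignard reagent 5 (not isolated), via organocopper reagent 6 (not isolated)
Conditions: 4, Mg, THF, 25 °C; CuBr·SMe2 (1 equiv per Grignard reagent), THF/Me2S, −45 °C; 3, −78 °C; aq NH4Cl at −78 °C
Reagents that add atoms: none
Why: syn-Carbocupration of an ynoate followed by cold protonation places the new chain (C3) cis to H, so the ester carbon (C6) ends up cis to the silyloxymethyl group (C15), which is the C4=C5 geometry of the target.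

**Step 3**
Reactants: 7 methyl (Z)-3-{[(tert-butyldimethylsilyl)oxy]methyl}-5-(1,3-dioxolan-2-yl)pent-2-enoate
Product: 8 (Z)-3-{[(tert-butyldimethylsilyl)oxy]methyl}-5-(1,3-dioxolan-2-yl)pent-2-en-1-ol
Conditions: DIBAL-H (2.2 equiv), CH2Cl2, −78 °C; aq potassium sodium tartrate
Reagents that add atoms: none
Why: DIBAL-H 1,2-reduction of an enoate should give the allylic alcohol without touching the alkene geometry, the acetal or the silyl ether.

**Step 4**
Reactants: 8 (Z)-3-{[(tert-butyldimethylsilyl)oxy]methyl}-5-(1,3-dioxolan-2-yl)pent-2-en-1-ol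
Product: 9 {[(2Z)-4-bromo-2-[2-(1,3-dioxolan-2-yl)ethyl]but-2-en-1-yl]oxy}(tert-butyl)dimethylsilane
Conditions: CBr4, PPh3, 2,6-lutidine, CH2Cl2, 0 °C
Reagents that add atoms: carbon tetrabromide, BrC(Br)(Br)Br
Why: The Appel reaction converts a primary allylic alcohol into the bromide by SN2 displacement under buffered, nearly neutral conditions, with retention of alkene geometry.

**Step 5**
Reactants: 9 {[(2Z)-4-bromo-2-[2-(1,3-dioxolan-2-yl)ethyl]but-2-en-1-yl]oxy}(tert-butyl)dimethylsilane; 10 (S)-3-hydroxy-γ-butyrolactone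
Product: 12 (3S,4S)-3-[(2Z)-3-{[(tert-butyldimethylsilyl)oxy]methyl}-5-(1,3-dioxolan-2-yl)pent-2-en-1-yl]-4-hydroxyoxolan-2-one (trans), via dilithio dianion 11 (not isolated)
Conditions: 10, LDA (2.2 equiv), THF/DMPU, −78 °C; 9, −78 °C to −30 °C; aq NH4Cl
Reagents that add atoms: none
Why: In this Fráter–Seebach-type alkylation the enolate of the β-alkoxide dianion attacks the allylic bromide (SN2, geometry retained) anti to the lithium alkoxide, which sets C7 trans to the carbinol oxygen.

**Step 6**
Reactants: 12 (3S,4S)-trans-3-alkyl-4-hydroxyoxolan-2-one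
Product: 13 (3S,4S)-3-[(2Z)-3-{[(tert-butyldimethylsilyl)oxy]methyl}-5-(1,3-dioxolan-2-yl)pent-2-en-1-yl]oxolane-2,4-diol (lactol, anomer mixture)
Conditions: DIBAL-H (2.5 equiv), CH2Cl2, −78 °C; aq potassium sodium tartrate
Reagents that add atoms: none
Why: Partial DIBAL-H reduction of a γ-lactone stops at the aluminium hemiacetal at −78 °C and should give the lactol, the free hydroxyl only consuming one extra equivalent.

**Step 7**
Reactants: 13 lactol
Product: 14 (2S,3R,5Z)-6-{[(tert-butyldimethylsilyl)oxy]methyl}-8-(1,3-dioxolan-2-yl)-3-ethynyloct-5-ene-1,2-diol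
Conditions: dimethyl (1-diazo-2-oxopropyl)phosphonate, K2CO3, MeOH, 0 °C to 25 °C
Reagents that add atoms: dimethyl (1-diazo-2-oxopropyl)phosphonate, COP(=O)(OC)C(=[N+]=[N-])C(C)=O
Why: The Ohira–Bestmann variant of the Seyferth–Gilbert homologation works on the open hydroxy-aldehyde form of lactols under mild carbonate conditions, turning C11 into a terminal alkyne (adding C13) while C7 is kept.

**Step 8**
Reactants: 14 alkynyl diol
Product: 15 (4R,5S)-4-[(2Z)-3-{[(tert-butyldimethylsilyl)oxy]methyl}-5-(1,3-dioxolan-2-yl)pent-2-en-1-yl]-5-(hydroxymethyl)-3-methylideneoxolan-2-one (cis)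
Conditions: Pd(OAc)2 (3 mol %), 2-PyPPh2 (12 mol %), TsOH (6 mol %), CO (20 bar), CH2Cl2, 45 °C
Reagents that add atoms: carbon monoxide, [C-]#[O+]
Why: Palladium-catalysed Markovnikov cyclocarbonylation of a homopropargylic alcohol gives the α-methylene-γ-butyrolactone (ring B) directly, the five-membered lactone through the secondary hydroxyl being favoured kinetically and thermodynamically over the six-membered one.

**Step 9**
Reactants: 15 hydroxymethyl lactone
Product: 16 (2S,3R)-3-[(2Z)-3-{[(tert-butyldimethylsilyl)oxy]methyl}-5-(1,3-dioxolan-2-yl)pent-2-en-1-yl]-4-methylidene-5-oxooxolane-2-carboxylic acid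
Conditions: TEMPO (20 mol %), PhI(OAc)2 (2.5 equiv), MeCN/pH 7 buffer, 25 °C
Reagents that add atoms: water, O
Why: The TEMPO/PhI(OAc)2 oxidation takes a primary alcohol through the aldehyde hydrate to the acid and leaves alkenes, the acetal and the silyl ether alone.

**Step 10**
Reactants: 16 lactone acid
Product: 17 tert-butyl (2S,3R)-3-[(2Z)-3-{[(tert-butyldimethylsilyl)oxy]methyl}-5-(1,3-dioxolan-2-yl)pent-2-en-1-yl]-4-methylidene-5-oxooxolane-2-carboxylate
Conditions: tert-butyl 2,2,2-trichloroacetimidate, CH2Cl2/cyclohexane, 25 °C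
Reagents that add atoms: tert-butyl 2,2,2-trichloroacetimidate, CC(C)(C)OC(=N)C(Cl)(Cl)Cl
Why: Imidate esterification is driven by the carboxylic acid itself, needs no base or added acid, and so spares the Michael acceptor and the acid-labile groups.

**Step 11**
Reactants: 17 tert-butyl ester
Product: 18 tert-butyl (2S,3R)-3-[(2Z)-5-(1,3-dioxolan-2-yl)-3-(hydroxymethyl)pent-2-en-1-yl]-4-methylidene-5-oxooxolane-2-carboxylate
Conditions: HF·pyridine, pyridine, THF, 0 °C
Reagents that add atoms: none
Why: Buffered fluoride desilylation frees the primary allylic C15 hydroxyl under non-basic, non-aqueous conditions that the α-methylene lactone, the dioxolane and the tert-butyl ester tolerate.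

**Step 12**
Reactants: 19 methyl (S)-3-hydroxy-2-methylpropanoate
Product: 20 methyl (S)-3-[(tert-butyldimethylsilyl)oxy]-2-methylpropanoate
Conditions: TBSCl, imidazole, DMF, 25 °C
Reagents that add atoms: tert-butyldimethylsilyl chloride, C[Si](C)(Cl)C(C)(C)C
Why: Standard silylation of a primary alcohol; the stereocentre comes from the chiral pool and is not touched.

**Step 13**
Reactants: 20 methyl (S)-3-[(tert-butyldimethylsilyl)oxy]-2-methylpropanoate
Product: 21 (S)-3-[(tert-butyldimethylsilyl)oxy]-2-methylpropanoic acid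
Conditions: LiOH, THF/MeOH/H2O, 0 °C; 1 M HCl to pH 4
Reagents that add atoms: lithium hydroxide, [Li+].[OH-]
Why: Cold saponification of the methyl ester is a routine way to this acid and is mild enough to avoid enolisation of the α-centre and β-elimination.

**Step 14**
Reactants: 18 allylic alcohol; 21 (S)-3-[(tert-butyldimethylsilyl)oxy]-2-methylpropanoic acid
Product: 22 tert-butyl (2S,3R)-3-[(2Z)-3-({[(2S)-3-[(tert-butyldimethylsilyl)oxy]-2-methylpropanoyl]oxy}methyl)-5-(1,3-dioxolan-2-yl)pent-2-en-1-yl]-4-methylidene-5-oxooxolane-2-carboxylate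
Conditions: DCC, DMAP (10 mol %), CH2Cl2, 0 °C to 25 °C
Reagents that add atoms: none
Why: Steglich esterification acylates the only free hydroxyl (C15) under neutral conditions; C1 is kept as the acetal so that no cyclic hemiacetal can compete.

**Step 15**
Reactants: 22 dioxolane ester
Product: 23 tert-butyl (2S,3R)-3-[(2Z)-3-({[(2S)-3-[(tert-butyldimethylsilyl)oxy]-2-methylpropanoyl]oxy}methyl)-6-oxohex-2-en-1-yl]-4-methylidene-5-oxooxolane-2-carboxylate
Conditions: Ce(OTf)3 (30 mol %), wet MeNO2, 25 °C
Reagents that add atoms: water, O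
Why: Lanthanide-triflate-catalysed acetal hydrolysis runs at almost neutral pH and should free the C1 aldehyde without loss of the silyl ether or the tert-butyl ester.

**Step 16**
Reactants: 23 aldehyde; 24 2-bromo-3,3-diethoxyprop-1-ene
Product: 26 tert-butyl (2S,3R)-3-[(2Z)-3-({[(2S)-3-[(tert-butyldimethylsilyl)oxy]-2-methylpropanoyl]oxy}methyl)-7-(diethoxymethyl)-6-hydroxyocta-2,7-dien-1-yl]-4-methylidene-5-oxooxolane-2-carboxylate (C1 epimers), via alkenylchromium reagent 25 (not isolated)
Conditions: CrCl2 (5 equiv), NiCl2 (2 mol %), DMF, 25 °C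
Reagents that add atoms: none
Why: The Nozaki–Hiyama–Kishi reaction adds an alkenyl halide to an aldehyde with full chemoselectivity over esters and lactones; the new C1 carbinol centre is not controlled and need not be, since it is destroyed in step 19.

**Step 17**
Reactants: 26 allylic alcohol
Product: 27 the C1 acetate of 26
Conditions: Ac2O, pyridine, DMAP (5 mol %), CH2Cl2, 0 °C
Reagents that add atoms: acetic anhydride, CC(=O)OC(C)=O
Why: Routine acetylation of the only free hydroxyl installs the leaving group for the elimination in step 19.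

**Step 18**
Reactants: 27 acetate
Product: 28 (2S,3R)-3-[(2Z)-6-acetoxy-7-formyl-3-({[(2S)-3-hydroxy-2-methylpropanoyl]oxy}methyl)octa-2,7-dien-1-yl]-4-methylidene-5-oxooxolane-2-carboxylic acid (seco acid, C1 epimers)
Conditions: TFA, CH2Cl2, H2O (few equiv), 0 °C to 25 °C
Reagents that add atoms: water, O
Why: One acidolysis removes the three acid-labile groups (tert-butyl ester, diethyl acetal, primary silyl ether), while the acetate next to the electron-poor alkene and the C15 ester, which would ionise only to a poorly stabilised allyl cation, should survive.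

**Step 19**
Reactants: 28 seco acid
Product: 31 (7R,8S)-15-{[(2S)-3-hydroxy-2-methylpropanoyl]oxy}-14-oxogermacra-1(10)E,4Z,11(13)-trien-12,8-olide, via lactonyl radical 29 (not isolated), via macrocyclic enolate 30 (not isolated)
Conditions: 4CzIPN (5 mol %), n-Bu4NOAc (20 mol %), degassed MeCN (0.5 mM), 450 nm LEDs, 25 °C
Reagents that add atoms: none
Why: Proposed new method: acetate deprotonates 28, excited 4CzIPN oxidises the carboxylate, and loss of CO2 gives the α-acyloxy radical 29 at C8, which adds to the unsubstituted CH2 terminus (C9) of the acetoxy enal; the resulting α-formyl radical is reduced by the 4CzIPN radical anion to enolate 30, which expels acetate from C1 (E1cB) and so regenerates the base. The closest known reaction types are the photoredox decarboxylative Giese macrocyclisation of peptide acids and the intermolecular decarboxylative allylation of α-oxy and α-amino acids with Morita–Baylis–Hillman acetates, and their combination in a ten-membered carbocycle closure is what is new. Ring A closes in the 10-endo-trig mode, helped by three rigid units in the tether (ring B, the C4=C5 alkene, the enal). The new C8 centre is controlled by C7: the chain leaves C7 on one face of the nearly planar ring-B radical and can reach C8 without eclipsing the C6–C7–C8–C9 array only from the opposite face, which gives the trans fusion (8S) whatever the configuration at C8 was in 28. The C1=C10 geometry comes from the E1cB step, which delivers the (E)-enal (CHO trans to C2, ring-cis), the isomer favoured both in open chains and in this ring, so both C1 epimers converge. The step needs ring closure to outrun intermolecular addition to an enal or an α-methylene lactone; this is secured by the dilution, by the high acceptor strength of the 2-substituted acrolein, and by the fact that 29 cannot reach its own exocyclic methylene (that would be a three- or four-membered closure).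

**Step 20**
Reactants: 31 macrocyclic enal
Product: 32 (7R,8S)-14-hydroxy-15-{[(2S)-3-hydroxy-2-methylpropanoyl]oxy}germacra-1(10)E,4Z,11(13)-trien-12,8-olide (CNP0241696.1)
Conditions: NaBH4, CeCl3·7H2O, MeOH, −78 °C
Reagents that add atoms: none
Why: Luche reduction is a fast 1,2-reduction of the aldehyde at −78 °C, which should leave the α-methylene lactone, the ester and both ring alkenes untouched, and it creates no stereocentre.

**Compound list**
1 | tert-butyldimethyl(prop-2-yn-1-yloxy)silane | C#CCO[Si](C)(C)C(C)(C)C | starting material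
2 | lithium acetylide of 1 | [Li]C#CCO[Si](C)(C)C(C)(C)C | intermediate
3 | methyl 4-[(tert-butyldimethylsilyl)oxy]but-2-ynoate | COC(=O)C#CCO[Si](C)(C)C(C)(C)C | intermediate
4 | 2-(2-bromoethyl)-1,3-dioxolane | BrCCC1OCCO1 | starting material
5 | [2-(1,3-dioxolan-2-yl)ethyl]magnesium bromide | Br[Mg]CCC1OCCO1 | intermediate
6 | [2-(1,3-dioxolan-2-yl)ethyl]copper | [Cu]CCC1OCCO1 | intermediate
7 | methyl (Z)-3-{[(tert-butyldimethylsilyl)oxy]methyl}-5-(1,3-dioxolan-2-yl)pent-2-enoate | COC(=O)/C=C(/CCC1OCCO1)CO[Si](C)(C)C(C)(C)C | intermediate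
8 | (Z)-3-{[(tert-butyldimethylsilyl)oxy]methyl}-5-(1,3-dioxolan-2-yl)pent-2-en-1-ol | OC/C=C(/CCC1OCCO1)CO[Si](C)(C)C(C)(C)C | intermediate
9 | {[(2Z)-4-bromo-2-[2-(1,3-dioxolan-2-yl)ethyl]but-2-en-1-yl]oxy}(tert-butyl)dimethylsilane | BrC/C=C(/CCC1OCCO1)CO[Si](C)(C)C(C)(C)C | intermediate
10 | (S)-3-hydroxy-γ-butyrolactone | O=C1C[C@H](O)CO1 | starting material
11 | dilithio dianion of 10 | [Li]OC1=C[C@H](O[Li])CO1 | intermediate
12 | (3S,4S)-trans-3-alkyl-4-hydroxyoxolan-2-one | O=C1OC[C@@H](O)[C@@H]1C/C=C(/CCC1OCCO1)CO[Si](C)(C)C(C)(C)C | intermediate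
13 | (3S,4S)-lactol, anomer mixture | OC1OC[C@@H](O)[C@@H]1C/C=C(/CCC1OCCO1)CO[Si](C)(C)C(C)(C)C | intermediate
14 | (2S,3R,5Z)-alkynyl diol | OC[C@@H](O)[C@@H](C#C)C/C=C(/CCC1OCCO1)CO[Si](C)(C)C(C)(C)C | intermediate
15 | (4R,5S)-cis-5-(hydroxymethyl)-3-methylidene lactone | C=C1C(=O)O[C@H](CO)[C@@H]1C/C=C(/CCC1OCCO1)CO[Si](C)(C)C(C)(C)C | intermediate
16 | (2S,3R)-lactone acid | C=C1C(=O)O[C@H](C(=O)O)[C@@H]1C/C=C(/CCC1OCCO1)CO[Si](C)(C)C(C)(C)C | intermediate
17 | tert-butyl ester of 16 | C=C1C(=O)O[C@H](C(=O)OC(C)(C)C)[C@@H]1C/C=C(/CCC1OCCO1)CO[Si](C)(C)C(C)(C)C | intermediate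
18 | C15 alcohol | C=C1C(=O)O[C@H](C(=O)OC(C)(C)C)[C@@H]1C/C=C(/CCC1OCCO1)CO | intermediate
19 | methyl (S)-3-hydroxy-2-methylpropanoate | COC(=O)[C@@H](C)CO | starting material
20 | methyl (S)-3-[(tert-butyldimethylsilyl)oxy]-2-methylpropanoate | COC(=O)[C@@H](C)CO[Si](C)(C)C(C)(C)C | intermediate
21 | (S)-3-[(tert-butyldimethylsilyl)oxy]-2-methylpropanoic acid | OC(=O)[C@@H](C)CO[Si](C)(C)C(C)(C)C | intermediate
22 | C15 ester, C1 dioxolane | C=C1C(=O)O[C@H](C(=O)OC(C)(C)C)[C@@H]1C/C=C(/CCC1OCCO1)COC(=O)[C@@H](C)CO[Si](C)(C)C(C)(C)C | intermediate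
23 | C1 aldehyde | C=C1C(=O)O[C@H](C(=O)OC(C)(C)C)[C@@H]1C/C=C(/CCC=O)COC(=O)[C@@H](C)CO[Si](C)(C)C(C)(C)C | intermediate
24 | 2-bromo-3,3-diethoxyprop-1-ene | C=C(Br)C(OCC)OCC | starting material
25 | (3,3-diethoxyprop-1-en-2-yl)chromium dichloride | C=C([Cr](Cl)Cl)C(OCC)OCC | intermediate
26 | C1 allylic alcohol, epimer mixture | C=C1C(=O)O[C@H](C(=O)OC(C)(C)C)[C@@H]1C/C=C(/CCC(O)C(=C)C(OCC)OCC)COC(=O)[C@@H](C)CO[Si](C)(C)C(C)(C)C | intermediate
27 | C1 acetate, epimer mixture | C=C1C(=O)O[C@H](C(=O)OC(C)(C)C)[C@@H]1C/C=C(/CCC(OC(C)=O)C(=C)C(OCC)OCC)COC(=O)[C@@H](C)CO[Si](C)(C)C(C)(C)C | intermediate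
28 | seco acid, C1 epimer mixture | C=C1C(=O)O[C@H](C(=O)O)[C@@H]1C/C=C(/CCC(OC(C)=O)C(=C)C=O)COC(=O)[C@@H](C)CO | intermediate
29 | C8 lactonyl radical | C=C1C(=O)O[CH][C@@H]1C/C=C(/CCC(OC(C)=O)C(=C)C=O)COC(=O)[C@@H](C)CO | intermediate
30 | macrocyclic β-acetoxy enolate | C=C1C(=O)O[C@H]2CC(=C[O-])C(OC(C)=O)CC/C(COC(=O)[C@@H](C)CO)=C/C[C@H]12 | intermediate
31 | macrocyclic C14 enal | C=C1C(=O)O[C@H]2C/C(C=O)=C\CC/C(COC(=O)[C@@H](C)CO)=C/C[C@H]12 | intermediate
32 | CNP0241696.1 | C=C1C(=O)O[C@H]2C/C(CO)=C\CC/C(COC(=O)[C@@H](C)CO)=C/C[C@H]12 | target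

**Step count**
Total step count: 20.
Longest linear sequence: 18 (steps 1–11 and 14–20).

**Steps most likely to fail**

1. **Step 19.** The ten-membered closure may be too slow. Intermolecular radical addition (oligomerisation), hydrogen-atom abstraction from allylic positions or solvent, or closure on the wrong face of the radical could then take over.
   - The fallback sets out from 23 and returns at 32. It keeps the decarboxylative radical construction of C8–C9 but makes it intermolecular, and it moves the ring closure to an olefination.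
   - TMSOTf/2,6-lutidine followed by water cleaves the tert-butyl ester of 23 to the acid aldehyde F1.
   - A photoredox decarboxylative Giese addition of F1 to excess tert-butyl 2-(diethoxyphosphoryl)acrylate follows. This doubly activated acceptor should outrun the α-methylene lactone, and attack anti to the C7 side chain should give the trans-lactone phosphonate F2.
   - An intramolecular Horner–Wadsworth–Emmons reaction (LiCl, i-Pr2NEt, MeCN, high dilution) closes ring A at C1=C10 to the macrocyclic tert-butyl enoate F3.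
   - TMSOTf/2,6-lutidine then gives the C14 acid F4.
   - Isobutyl chloroformate/N-methylmorpholine followed by NaBH4 at −20 °C reduces the mixed anhydride to the silyl-protected target F5.
   - HF·pyridine gives 32.

2. **Step 8.** Control may be lost in the hydropalladation/carbonylation: lactonisation through the primary hydroxyl, acid-induced loss of the acetal or silyl ether, or enyne cycloisomerisation.
   - The fallback sets out from 14 and returns at 15. It separates metalation from carbonylation and runs under basic conditions.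
   - α-Selective nickel-catalysed hydroalumination (Ni(dppp)Cl2, excess DIBAL-H, THF) followed by I2 gives the 2-iodoalkene diol F6.
   - Carbonylative lactonisation of F6 by oxidative addition (Pd(PPh3)4, CO 1 bar, Et3N, THF, 50 °C) gives 15.

3. **Step 16.** Activation of the alkenyl bromide by zerovalent nickel may be sluggish. Pinacol coupling or reduction of the aldehyde, or conjugate reduction of the exocyclic methylene by divalent chromium, could then compete.
   - The fallback sets out from 23 and returns at 28. It replaces the organometallic addition by an organocatalytic C–C bond formation at the aldehyde oxidation level.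
   - A Morita–Baylis–Hillman reaction of 23 with acrolein (quinuclidine, MeOH co-solvent) gives the hydroxy enal F7.
   - Ac2O/pyridine gives the acetoxy enal F8.
   - TFA/CH2Cl2/H2O removes the tert-butyl ester and the silyl ether to give 28.

**Further compounds**
F1 | step 19 | acid aldehyde (tert-butyl ester of 23 cleaved) | C=C1C(=O)O[C@H](C(=O)O)[C@@H]1C/C=C(/CCC=O)COC(=O)[C@@H](C)CO[Si](C)(C)C(C)(C)C
F2 | step 19 | trans-lactone phosphonate (C10 epimers) | C=C1C(=O)O[C@@H](CC(C(=O)OC(C)(C)C)P(=O)(OCC)OCC)[C@@H]1C/C=C(/CCC=O)COC(=O)[C@@H](C)CO[Si](C)(C)C(C)(C)C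
F3 | step 19 | macrocyclic tert-butyl enoate | C=C1C(=O)O[C@H]2C/C(C(=O)OC(C)(C)C)=C\CC/C(COC(=O)[C@@H](C)CO[Si](C)(C)C(C)(C)C)=C/C[C@H]12
F4 | step 19 | macrocyclic C14 acid | C=C1C(=O)O[C@H]2C/C(C(=O)O)=C\CC/C(COC(=O)[C@@H](C)CO[Si](C)(C)C(C)(C)C)=C/C[C@H]12
F5 | step 19 | silyl-protected target | C=C1C(=O)O[C@H]2C/C(CO)=C\CC/C(COC(=O)[C@@H](C)CO[Si](C)(C)C(C)(C)C)=C/C[C@H]12
F6 | step 8 | 2-iodoalkene diol | OC[C@@H](O)[C@@H](C(=C)I)C/C=C(/CCC1OCCO1)CO[Si](C)(C)C(C)(C)C
F7 | step 16 | hydroxy enal (C1 epimers) | C=C1C(=O)O[C@H](C(=O)OC(C)(C)C)[C@@H]1C/C=C(/CCC(O)C(=C)C=O)COC(=O)[C@@H](C)CO[Si](C)(C)C(C)(C)C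
F8 | step 16 | acetoxy enal (C1 epimers) | C=C1C(=O)O[C@H](C(=O)OC(C)(C)C)[C@@H]1C/C=C(/CCC(OC(C)=O)C(=C)C=O)COC(=O)[C@@H](C)CO[Si](C)(C)C(C)(C)C
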